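**Retrosynthetic overview**
- Last step: reductive unmasking of a trichloroethyl-protected sulfate and a diphenylmethylene ketal on the finished flavone. The sulfate position is fixed early on the ring B building block, where the ketal ties up two of the three gallaldehyde hydroxyls.
- Ring C (the only ring made) closes last, by O1–C2 bond formation: acid-triggered 6-endo cyclisation of a 2-hydroxyaryl ynone, in the same pot as MOM removal.
- Key C4–C3 bond: the ring A aldehyde reacts as an acyl anion (Breslow intermediate of an N-heterocyclic carbene) with a ring B alkynyl(phenyl)iodonium salt (alkynyl cation equivalent) to give the ynone.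
- Ring B partner: 3,4,5-trihydroxybenzaldehyde → ketal → terminal alkyne → trichloroethyl sulfate → iodonium salt.
- Ring A partner: 2,4,6-trihydroxybenzaldehyde → tris-MOM ether. Rings A and B are bought.

Assumption: the target has no stereocentre or stereogenic double bond, so no stereocontrol is needed; the sulfate is obtained as its ammonium salt and written as the neutral hydrogen sulfate.

**Step 1**
Reactants: 1 3,4,5-trihydroxybenzaldehyde
Product: 2 7-hydroxy-2,2-diphenyl-1,3-benzodioxole-5-carbaldehyde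
Conditions: Ph2CCl2 (1.2 equiv), Ph2O, 175 °C, 30 min
Reagents that add atoms: dichlorodiphenylmethane, ClC(Cl)(c1ccccc1)c1ccccc1
Why: Catechol ketalisation (double substitution at the gem-dichloride) can only bridge two adjacent hydroxyls, and the two possible pairs are symmetry-equivalent, so a single ketal with one free phenol results.

**Step 2**
Reactants: 2 7-hydroxy-2,2-diphenyl-1,3-benzodioxole-5-carbaldehyde
Product: 3 6-ethynyl-2,2-diphenyl-1,3-benzodioxol-4-ol
Conditions: dimethyl (1-diazo-2-oxopropyl)phosphonate (1.3 equiv), K2CO3 (3 equiv), MeOH, rt, 12 h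
Reagents that add atoms: dimethyl (1-diazo-2-oxopropyl)phosphonate (Ohira–Bestmann reagent), CC(=O)C(=[N+]=[N-])P(=O)(OC)OC
Why: Seyferth–Gilbert homologation in its Ohira–Bestmann form converts the aldehyde into the terminal alkyne; the phenoxide sits meta to the aldehyde and does not deactivate it.

**Step 3**
Reactants: 3 6-ethynyl-2,2-diphenyl-1,3-benzodioxol-4-ol
Product: 4 6-ethynyl-2,2-diphenyl-1,3-benzodioxol-4-yl 2,2,2-trichloroethyl sulfate
Conditions: Cl3CCH2OSO2Cl (1.3 equiv), Et3N (1.5 equiv), DMAP (0.2 equiv), THF, 0 °C to rt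
Reagents that add atoms: 2,2,2-trichloroethyl chlorosulfate, ClS(=O)(=O)OCC(Cl)(Cl)Cl
Why: DMAP-catalysed sulfuryl transfer to the only free phenol installs the sulfate as a neutral, acid-stable diester at the position that becomes 3'.

**Step 4**
Reactants: 4 6-ethynyl-2,2-diphenyl-1,3-benzodioxol-4-yl 2,2,2-trichloroethyl sulfate
Product: 5 phenyl[(2,2-diphenyl-7-{[(2,2,2-trichloroethoxy)sulfonyl]oxy}-1,3-benzodioxol-5-yl)ethynyl]iodonium 4-methylbenzenesulfonate
Conditions: PhI(OH)OTs (1.2 equiv), 4 Å MS, CH2Cl2, rt, 16 h; precipitation with Et2O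
Reagents that add atoms: [hydroxy(tosyloxy)iodo]benzene (Koser reagent), Cc1ccc(cc1)S(=O)(=O)OI(O)c1ccccc1
Why: Koser-type reaction of an aryl acetylene with the trivalent iodine reagent (ligand exchange at iodine with loss of water) gives the alkynyl(phenyl)iodonium tosylate, which turns the acetylenic carbon into an electrophile.

**Step 5**
Reactants: 6 2,4,6-trihydroxybenzaldehyde
Product: 7 2,4,6-tris(methoxymethoxy)benzaldehyde
Conditions: NaH (3.6 equiv), MOMCl (3.6 equiv), DMF, 0 °C to rt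
Reagents that add atoms: chloromethyl methyl ether, COCCl
Why: Williamson-type O-alkylation of all three phenoxides; NaH is needed because the two hydrogen-bonded ortho hydroxyls resist amine bases.

**Step 6**
Reactants: 7 2,4,6-tris(methoxymethoxy)benzaldehyde; 5 phenyl[(2,2-diphenyl-7-{[(2,2,2-trichloroethoxy)sulfonyl]oxy}-1,3-benzodioxol-5-yl)ethynyl]iodonium 4-methylbenzenesulfonate
Product: 10 6-(5,7-dihydroxy-4-oxo-4H-chromen-2-yl)-2,2-diphenyl-1,3-benzodioxol-4-yl 2,2,2-trichloroethyl sulfate, via tris-MOM ynone 8 (not isolated), via trihydroxy ynone 9 (not isolated)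
Conditions: 2-(pentafluorophenyl)-6,7-dihydro-5H-pyrrolo[2,1-c][1,2,4]triazol-2-ium tetrafluoroborate (20 mol%), iPr2NEt (1.5 equiv), toluene, −40 °C, slow addition of 5, then 0 °C; then MeOH, HCl (1 M), 45 °C
Reagents that add atoms: none
Why: N-heterocyclic-carbene-catalysed C–H alkynylation of an aldehyde, in which the Breslow intermediate of 7 (acyl anion equivalent) attacks the acetylenic carbon of the iodonium salt and expels iodobenzene to give ynone 8, after which acid strips the MOM groups and the freed ortho phenol closes ring C by 6-endo-dig oxa-Michael addition (self-benzoin of the doubly ortho-substituted aldehyde is blocked and the sp-carbon electrophile is sterically undemanding).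

**Step 7**
Reactants: 10 6-(5,7-dihydroxy-4-oxo-4H-chromen-2-yl)-2,2-diphenyl-1,3-benzodioxol-4-yl 2,2,2-trichloroethyl sulfate
Product: 11 tricetin 3'-sulfate, 5-(5,7-dihydroxy-4-oxo-4H-chromen-2-yl)-2,3-dihydroxyphenyl hydrogen sulfate
Conditions: Pd(OH)2/C (20 wt%), H2 (1 atm), HCO2NH4 (5 equiv), MeOH/THF 1:1, rt
Reagents that add atoms: none
Why: Catalytic hydrogenolysis of the doubly benzylic ketal C–O bonds and formate-driven reductive β-elimination of the trichloroethyl group (loss of chloride and 1,1-dichloroethene) free the catechol and the sulfate monoester together, while the flavone C2=C3 bond and the aryl sulfate anion are inert at room temperature.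

**Compound list**
1 | 3,4,5-trihydroxybenzaldehyde | O=Cc1cc(O)c(O)c(O)c1 | starting material
2 | 7-hydroxy-2,2-diphenyl-1,3-benzodioxole-5-carbaldehyde | O=Cc1cc(O)c2OC(c3ccccc3)(c3ccccc3)Oc2c1 | intermediate
3 | 6-ethynyl-2,2-diphenyl-1,3-benzodioxol-4-ol | C#Cc1cc(O)c2OC(c3ccccc3)(c3ccccc3)Oc2c1 | intermediate
4 | 6-ethynyl-2,2-diphenyl-1,3-benzodioxol-4-yl 2,2,2-trichloroethyl sulfate | C#Cc1cc(OS(=O)(=O)OCC(Cl)(Cl)Cl)c2OC(c3ccccc3)(c3ccccc3)Oc2c1 | intermediate
5 | phenyl[(2,2-diphenyl-7-{[(2,2,2-trichloroethoxy)sulfonyl]oxy}-1,3-benzodioxol-5-yl)ethynyl]iodonium 4-methylbenzenesulfonate | Cc1ccc(cc1)S(=O)(=O)[O-].ClC(Cl)(Cl)COS(=O)(=O)Oc1cc(C#C[I+]c2ccccc2)cc2OC(c3ccccc3)(c3ccccc3)Oc12 | intermediate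
6 | 2,4,6-trihydroxybenzaldehyde | O=Cc1c(O)cc(O)cc1O | starting material
7 | 2,4,6-tris(methoxymethoxy)benzaldehyde | COCOc1cc(OCOC)c(C=O)c(OCOC)c1 | intermediate
8 | 3-(2,2-diphenyl-7-{[(2,2,2-trichloroethoxy)sulfonyl]oxy}-1,3-benzodioxol-5-yl)-1-[2,4,6-tris(methoxymethoxy)phenyl]prop-2-yn-1-one | COCOc1cc(OCOC)c(C(=O)C#Cc2cc(OS(=O)(=O)OCC(Cl)(Cl)Cl)c3OC(c4ccccc4)(c4ccccc4)Oc3c2)c(OCOC)c1 | intermediate
9 | 3-(2,2-diphenyl-7-{[(2,2,2-trichloroethoxy)sulfonyl]oxy}-1,3-benzodioxol-5-yl)-1-(2,4,6-trihydroxyphenyl)prop-2-yn-1-one | O=C(C#Cc1cc(OS(=O)(=O)OCC(Cl)(Cl)Cl)c2OC(c3ccccc3)(c3ccccc3)Oc2c1)c1c(O)cc(O)cc1O | intermediate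
10 | 6-(5,7-dihydroxy-4-oxo-4H-chromen-2-yl)-2,2-diphenyl-1,3-benzodioxol-4-yl 2,2,2-trichloroethyl sulfate | O=c1cc(-c2cc(OS(=O)(=O)OCC(Cl)(Cl)Cl)c3OC(c4ccccc4)(c4ccccc4)Oc3c2)oc2cc(O)cc(O)c12 | intermediate
11 | tricetin 3'-sulfate, 5-(5,7-dihydroxy-4-oxo-4H-chromen-2-yl)-2,3-dihydroxyphenyl hydrogen sulfate | O=c1cc(-c2cc(O)c(O)c(OS(=O)(=O)O)c2)oc2cc(O)cc(O)c12 | target

**Totals**
Total step count: 7. Longest linear sequence: 6 (steps 1, 2, 3, 4, 6, 7).

**Steps most likely to fail, with fallbacks**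

Step 6. The aldehyde of 7 is electron-rich and flanked by two ortho ethers, so Breslow intermediate formation may be slow and the free carbene may instead be alkynylated by 5. The fallback sets out from 3 and 7 and comes back to the route at 8, using normal-polarity acetylide chemistry. The dianion of 3 (n-BuLi, 2.1 equiv, THF, −78 °C) adds to aldehyde 7 to give racemic 3-(7-hydroxy-2,2-diphenyl-1,3-benzodioxol-5-yl)-1-[2,4,6-tris(methoxymethoxy)phenyl]prop-2-yn-1-ol F1. MnO2 (CH2Cl2, rt) oxidises this to 3-(7-hydroxy-2,2-diphenyl-1,3-benzodioxol-5-yl)-1-[2,4,6-tris(methoxymethoxy)phenyl]prop-2-yn-1-one F2. Sulfation of its phenol under the conditions of step 3 gives isolated 8, which is then treated with HCl/MeOH as in the second stage of step 6 to reach 10.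

Step 4. Direct reaction of the aryl acetylene with the Koser reagent may give addition products or an unstable salt. The fallback sets out from 4 and comes back to the route at 8, forming the carbon–iodine bond by silicon exchange instead of C–H substitution. C-silylation of 4 (TMSOTf, Et3N, Zn(OTf)2 cat., CH2Cl2) gives 2,2-diphenyl-6-[(trimethylsilyl)ethynyl]-1,3-benzodioxol-4-yl 2,2,2-trichloroethyl sulfate F3. Treatment with PhI(OAc)2 and TfOH (CH2Cl2, 0 °C) gives phenyl[(2,2-diphenyl-7-{[(2,2,2-trichloroethoxy)sulfonyl]oxy}-1,3-benzodioxol-5-yl)ethynyl]iodonium trifluoromethanesulfonate F4. This salt takes the place of 5 in step 6.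

Step 7. Ketal hydrogenolysis may be slow, or the C2=C3 bond may be reduced on prolonged exposure to the catalyst. The fallback sets out from 10 and comes back to the route at 11 without any hydrogenation catalyst. Aqueous AcOH (80%, 90 °C) hydrolyses the ketal to give 5-(5,7-dihydroxy-4-oxo-4H-chromen-2-yl)-2,3-dihydroxyphenyl 2,2,2-trichloroethyl sulfate F5. Zn dust with HCO2NH4 in MeOH at rt then removes the trichloroethyl group to give 11.

**Further compounds**
F1 | step 6 | 3-(7-hydroxy-2,2-diphenyl-1,3-benzodioxol-5-yl)-1-[2,4,6-tris(methoxymethoxy)phenyl]prop-2-yn-1-ol (racemic) | COCOc1cc(OCOC)c(C(O)C#Cc2cc(O)c3OC(c4ccccc4)(c4ccccc4)Oc3c2)c(OCOC)c1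
F2 | step 6 | 3-(7-hydroxy-2,2-diphenyl-1,3-benzodioxol-5-yl)-1-[2,4,6-tris(methoxymethoxy)phenyl]prop-2-yn-1-one | COCOc1cc(OCOC)c(C(=O)C#Cc2cc(O)c3OC(c4ccccc4)(c4ccccc4)Oc3c2)c(OCOC)c1
F3 | step 4 | 2,2-diphenyl-6-[(trimethylsilyl)ethynyl]-1,3-benzodioxol-4-yl 2,2,2-trichloroethyl sulfate | C[Si](C)(C)C#Cc1cc(OS(=O)(=O)OCC(Cl)(Cl)Cl)c2OC(c3ccccc3)(c3ccccc3)Oc2c1
F4 | step 4 | phenyl[(2,2-diphenyl-7-{[(2,2,2-trichloroethoxy)sulfonyl]oxy}-1,3-benzodioxol-5-yl)ethynyl]iodonium trifluoromethanesulfonate | [O-]S(=O)(=O)C(F)(F)F.ClC(Cl)(Cl)COS(=O)(=O)Oc1cc(C#C[I+]c2ccccc2)cc2OC(c3ccccc3)(c3ccccc3)Oc12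
F5 | step 7 | 5-(5,7-dihydroxy-4-oxo-4H-chromen-2-yl)-2,3-dihydroxyphenyl 2,2,2-trichloroethyl sulfate | O=c1cc(-c2cc(O)c(O)c(OS(=O)(=O)OCC(Cl)(Cl)Cl)c2)oc2cc(O)cc(O)c12
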